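Each chroman is cut at C4–C4a, the bond joining the C4 methylene of ring C to ring A, while O1–C2 and the C2 stereocentre are kept. Both arms thus become aryl propargyl ethers on a tribenzylated benzotropolone core. In one operation a cationic monovalent gold catalyst closes both rings C by 6-endo attack of the electron-rich ring A ortho carbons on the terminal alkynes, giving a bis-flav-3-ene whose C3=C4 alkenes let C2 direct C3. The precursor is the (S,S)-bis[1-(3,5-dibenzyloxyphenoxy)propargyl] benzotropolone, made from a dialdehyde core by alkynylation, asymmetric ketone reduction and Mitsunobu inversion. Hydroboration, oxidation–reduction, galloylation and hydrogenolysis finish the target.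

Key step: step 8

Remark on the chemistry: the benzotropolone is handled as its benzenoid 5-one tautomer (tropolone oxygen at C6). By CIP ranking (silylethynyl > aryl > ethynyl), the propargylic centres that become the 2R flavan carbons are S in the silylated carbinols, R in the free ethynyl carbinols, and S in the aryl propargyl ethers and the 2H-chromenes.

**Step 1**
Reactants: 1 3,4-dihydroxybenzaldehyde; 2 2,3,4-trihydroxybenzaldehyde
Product: 4 3,4,6-trihydroxy-5-oxo-5H-benzo[7]annulene-1,7-dicarbaldehyde, via 4-formyl-1,2-benzoquinone 3 (not isolated)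
Conditions: NaIO3, H2O/acetone, 0 °C to rt (1 in moderate excess)
Reagents that add atoms: none
Why: Purpurogallin-type oxidative benzotropolone condensation, in which iodate oxidises 1 to quinone 3, C5 of 2 (ortho and para to hydroxyls, meta to the formyl group) adds to C6 of 3, and reoxidation, ring closure onto the central oxygenated carbon of 2 and loss of C4 of 2 as CO2 should leave the tropolone ring with formyl groups at C1 and C7; only C5 of 2 has a hydroxylated neighbour that can be extruded, which fixes the regiochemistry.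

**Step 2**
Reactants: 4 3,4,6-trihydroxy-5-oxo-5H-benzo[7]annulene-1,7-dicarbaldehyde; 5 benzyl bromide
Product: 6 3,4,6-tris(benzyloxy)-5-oxo-5H-benzo[7]annulene-1,7-dicarbaldehyde
Conditions: BnBr, K2CO3, Bu4NI (cat.), DMF, 50 °C
Reagents that add atoms: benzyl bromide 5, BrCc1ccccc1
Why: Williamson etherification of the three acidic hydroxyls; the tropolone should be alkylated at O6 because only the 5-one form keeps the benzo ring benzenoid, and excess reagent with warming should overcome the hydrogen bond of the peri 4-hydroxyl.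

**Step 3**
Reactants: 6 3,4,6-tris(benzyloxy)-5-oxo-5H-benzo[7]annulene-1,7-dicarbaldehyde; 7 trimethylsilylacetylene
Product: 8 3,4,6-tris(benzyloxy)-1,7-bis[1-hydroxy-3-(trimethylsilyl)prop-2-yn-1-yl]-5H-benzo[7]annulen-5-one (mixture of diastereomers)
Conditions: 7, n-BuLi, THF, −78 °C; then 6, −78 °C; aq. NH4Cl
Reagents that add atoms: trimethylsilylacetylene 7, C#C[Si](C)(C)C
Why: 1,2-Addition of the lithium acetylide to both aldehydes, which at −78 °C should react far faster than the poorly electrophilic tropolone ether carbonyl; the carbinol centres are uncontrolled here and are erased in step 4.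

**Step 4**
Reactants: 8 bis-carbinol mixture
Product: 9 3,4,6-tris(benzyloxy)-1,7-bis[3-(trimethylsilyl)prop-2-ynoyl]-5H-benzo[7]annulen-5-one
Conditions: Dess–Martin periodinane, CH2Cl2, 0 °C to rt
Reagents that add atoms: none
Why: Dess–Martin oxidation of benzylic propargylic alcohols to ynones under near-neutral conditions that spare silyl alkynes and benzyl ethers.

**Step 5**
Reactants: 9 bis-ynone
Product: 10 3,4,6-tris(benzyloxy)-1,7-bis[(1S)-1-hydroxy-3-(trimethylsilyl)prop-2-yn-1-yl]-5H-benzo[7]annulen-5-one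
Conditions: RuCl[(S,S)-TsDPEN](p-cymene) (5 mol%), HCO2H/Et3N (5:2), CH2Cl2, rt
Reagents that add atoms: none
Why: Noyori asymmetric transfer hydrogenation, in which outer-sphere hydride transfer should place the alkynyl group beside the η6-arene while the ortho-substituted, twisted aryl group is the bystander, so the (S,S)-ligand should give both S carbinols, and the electron-rich tropone carbonyl should not be reduced.

**Step 6**
Reactants: 10 (S,S)-bis(silylpropargylic) diol
Product: 11 3,4,6-tris(benzyloxy)-1,7-bis[(1R)-1-hydroxyprop-2-yn-1-yl]-5H-benzo[7]annulen-5-one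
Conditions: Bu4NF, AcOH, THF, 0 °C
Reagents that add atoms: none
Why: Fluoride-induced protodesilylation of the alkynylsilanes, buffered so that neither the tropolone benzyl ether nor the propargylic C–H bonds meet free base; the configuration is untouched and only the descriptor changes.

**Step 7**
Reactants: 11 (R,R)-bis(propargylic) diol; 12 3,5-bis(benzyloxy)phenol
Product: 13 3,4,6-tris(benzyloxy)-1,7-bis[(1S)-1-(3,5-bis(benzyloxy)phenoxy)prop-2-yn-1-yl]-5H-benzo[7]annulen-5-one
Conditions: 12 (2.4 equiv), PPh3, DIAD, toluene, 0 °C to rt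
Reagents that add atoms: 3,5-bis(benzyloxy)phenol 12, Oc1cc(OCc2ccccc2)cc(OCc2ccccc2)c1
Why: Mitsunobu etherification, in which SN2 attack of the phenoxide on each alkoxyphosphonium ion should invert both carbinol centres (R,R to S,S), a non-polar solvent and low temperature keeping the displacement concerted.

**Step 8**
Reactants: 13 (S,S)-bis(aryl propargyl ether)
Product: 14 3,4,6-tris(benzyloxy)-1,7-bis[(2S)-5,7-bis(benzyloxy)-2H-chromen-2-yl]-5H-benzo[7]annulen-5-one
Conditions: Ph3PAuNTf2 (5 mol% per alkyne), CH2Cl2, 0 °C to rt, dark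
Reagents that add atoms: none
Why: The cationic monovalent gold centre binds each terminal alkyne as a π-complex, the ring A carbon ortho to the ether oxygen (also ortho and para to benzyloxy groups) attacks the terminal alkyne carbon anti to gold in a Friedel–Crafts sense, and rearomatisation with protodeauration of the vinylgold species releases the C3=C4 alkene and the catalyst. The closest known reaction type is the gold- or platinum-catalysed intramolecular hydroarylation of aryl propargyl ethers to 2H-chromenes. Each of the two pyran rings (ring C of either arm) closes in the 6-endo-dig mode, forming C4–C4a. No stereocentre is created, and C2 of each arm is carried through because no bond to it is made or broken. The step needs 6-endo over 5-exo closure, which attack at the unsubstituted alkyne terminus and the three-atom tether should secure. It also needs ring closure to outrun ionisation of the C2–O bond, which the highly nucleophilic ring A with two equivalent ortho carbons, the acceptor character of the tropone-containing core, the weakly coordinating NTf2 counter-ion and the low temperature should secure.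

**Step 9**
Reactants: 14 (S,S)-bis-flav-3-ene
Product: 16 3,4,6-tris(benzyloxy)-1,7-bis[(2R,3S)-5,7-bis(benzyloxy)-3-hydroxychroman-2-yl]-5H-benzo[7]annulen-5-one (2,3-trans in both units), via bis(C3-borane) adduct 15 (not isolated)
Conditions: BH3·THF (2.5 equiv), THF, 0 °C; then 30% H2O2, aq. NaOAc, 0 °C to rt
Reagents that add atoms: borane (as BH3·THF), B (boron is held only in 15); hydrogen peroxide, OO
Why: Hydroboration–oxidation, in which boron should add to C3 (the electron-rich terminus of the ring A styrene-type alkene, remote from the arene) on the face opposite to the C2 substituent, and oxidation with retention should give each 3-hydroxyl trans to its C2 aryl group.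

**Step 10**
Reactants: 16 bis(2,3-trans-flavan-3-ol)
Product: 17 3,4,6-tris(benzyloxy)-1,7-bis[(2R)-5,7-bis(benzyloxy)-3-oxochroman-2-yl]-5H-benzo[7]annulen-5-one
Conditions: Dess–Martin periodinane, CH2Cl2, 0 °C to rt
Reagents that add atoms: none
Why: Dess–Martin oxidation to the flavan-3-ones without base, so the C2 centres alpha to the new ketones should not enolise.

**Step 11**
Reactants: 17 bis(flavan-3-one)
Product: 18 3,4,6-tris(benzyloxy)-1,7-bis[(2R,3R)-5,7-bis(benzyloxy)-3-hydroxychroman-2-yl]-5H-benzo[7]annulen-5-one (2,3-cis in both units)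
Conditions: LiBH(sec-Bu)3, THF, −78 °C; aq. NH4Cl
Reagents that add atoms: none
Why: Substrate-controlled ketone reduction, in which the bulky hydride should attack each C3 carbonyl from the face opposite to the C2 aryl group to give the cis alcohols; at −78 °C the saturated ketones should react far faster than the vinylogous-ester carbonyl of the tropolone ether.

**Step 12**
Reactants: 18 bis(2,3-cis-flavan-3-ol); 19 3,4,5-tris(benzyloxy)benzoic acid
Product: 20 3,4,6-tris(benzyloxy)-1,7-bis[(2R,3R)-5,7-bis(benzyloxy)-3-(3,4,5-tris(benzyloxy)benzoyloxy)chroman-2-yl]-5H-benzo[7]annulen-5-one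
Conditions: 19 (3 equiv), DCC, DMAP, CH2Cl2, rt
Reagents that add atoms: 3,4,5-tris(benzyloxy)benzoic acid 19, O=C(O)c1cc(OCc2ccccc2)c(OCc2ccccc2)c(OCc2ccccc2)c1
Why: Steglich esterification, which acylates the hindered axial hydroxyls at oxygen and leaves the C3 configuration untouched.

**Step 13**
Reactants: 20 perbenzylated digallate
Product: 21 3,4,6-trihydroxy-1,7-bis[(2R,3R)-5,7-dihydroxy-3-(3,4,5-trihydroxybenzoyloxy)chroman-2-yl]-5H-benzo[7]annulen-5-one (CNP0283148.1)
Conditions: H2 (1 atm), Pd(OH)2/C, THF/MeOH, rt, degassed work-up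
Reagents that add atoms: none
Why: Hydrogenolysis of all thirteen benzyl ethers under neutral conditions, under which the gallate esters, the O1–C2 bonds and the tropolone ring should survive at ambient pressure.

**Compound list**

1 | 3,4-dihydroxybenzaldehyde | O=Cc1ccc(O)c(O)c1 | starting material
2 | 2,3,4-trihydroxybenzaldehyde | O=Cc1ccc(O)c(O)c1O | starting material
3 | 4-formyl-1,2-benzoquinone | O=CC1=CC(=O)C(=O)C=C1 | intermediate (not isolated)
4 | 3,4,6-trihydroxy-5-oxo-5H-benzo[7]annulene-1,7-dicarbaldehyde | O=Cc1ccc2c(C=O)cc(O)c(O)c2c(=O)c1O | intermediate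
5 | benzyl bromide | BrCc1ccccc1 | starting material
6 | 3,4,6-tris(benzyloxy)-5-oxo-5H-benzo[7]annulene-1,7-dicarbaldehyde | O=Cc1ccc2c(C=O)cc(OCc3ccccc3)c(OCc3ccccc3)c2c(=O)c1OCc1ccccc1 | intermediate
7 | trimethylsilylacetylene | C#C[Si](C)(C)C | starting material
8 | 3,4,6-tris(benzyloxy)-1,7-bis[1-hydroxy-3-(trimethylsilyl)prop-2-yn-1-yl]-5H-benzo[7]annulen-5-one, diastereomer mixture | C[Si](C)(C)C#CC(O)c1ccc2c(C(O)C#C[Si](C)(C)C)cc(OCc3ccccc3)c(OCc3ccccc3)c2c(=O)c1OCc1ccccc1 | intermediate
9 | 3,4,6-tris(benzyloxy)-1,7-bis[3-(trimethylsilyl)prop-2-ynoyl]-5H-benzo[7]annulen-5-one | C[Si](C)(C)C#CC(=O)c1ccc2c(C(=O)C#C[Si](C)(C)C)cc(OCc3ccccc3)c(OCc3ccccc3)c2c(=O)c1OCc1ccccc1 | intermediate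
10 | 3,4,6-tris(benzyloxy)-1,7-bis[(1S)-1-hydroxy-3-(trimethylsilyl)prop-2-yn-1-yl]-5H-benzo[7]annulen-5-one | C[Si](C)(C)C#C[C@@H](O)c1ccc2c([C@@H](C#C[Si](C)(C)C)O)cc(OCc3ccccc3)c(OCc3ccccc3)c2c(=O)c1OCc1ccccc1 | intermediate
11 | 3,4,6-tris(benzyloxy)-1,7-bis[(1R)-1-hydroxyprop-2-yn-1-yl]-5H-benzo[7]annulen-5-one | C#C[C@@H](O)c1ccc2c([C@@H](C#C)O)cc(OCc3ccccc3)c(OCc3ccccc3)c2c(=O)c1OCc1ccccc1 | intermediate
12 | 3,5-bis(benzyloxy)phenol | Oc1cc(OCc2ccccc2)cc(OCc2ccccc2)c1 | starting material
13 | 3,4,6-tris(benzyloxy)-1,7-bis[(1S)-1-(3,5-bis(benzyloxy)phenoxy)prop-2-yn-1-yl]-5H-benzo[7]annulen-5-one | C#C[C@H](Oc1cc(OCc2ccccc2)cc(OCc2ccccc2)c1)c1ccc2c([C@H](C#C)Oc3cc(OCc4ccccc4)cc(OCc4ccccc4)c3)cc(OCc3ccccc3)c(OCc3ccccc3)c2c(=O)c1OCc1ccccc1 | intermediate (key-step precursor)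
14 | 3,4,6-tris(benzyloxy)-1,7-bis[(2S)-5,7-bis(benzyloxy)-2H-chromen-2-yl]-5H-benzo[7]annulen-5-one | C1=Cc2c(OCc3ccccc3)cc(OCc3ccccc3)cc2O[C@@H]1c1ccc2c([C@H]3Oc4cc(OCc5ccccc5)cc(OCc5ccccc5)c4C=C3)cc(OCc3ccccc3)c(OCc3ccccc3)c2c(=O)c1OCc1ccccc1 | intermediate (key-step product)
15 | bis(C3-borane) adduct of 14, drawn as the monoalkylborane, boron on C3 trans to the C2 aryl group in both units | B[C@H]1Cc2c(OCc3ccccc3)cc(OCc3ccccc3)cc2O[C@@H]1c1ccc2c([C@H]3Oc4cc(OCc5ccccc5)cc(OCc5ccccc5)c4C[C@@H]3B)cc(OCc3ccccc3)c(OCc3ccccc3)c2c(=O)c1OCc1ccccc1 | intermediate (not isolated)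
16 | 3,4,6-tris(benzyloxy)-1,7-bis[(2R,3S)-5,7-bis(benzyloxy)-3-hydroxychroman-2-yl]-5H-benzo[7]annulen-5-one | O[C@H]1Cc2c(OCc3ccccc3)cc(OCc3ccccc3)cc2O[C@@H]1c1ccc2c([C@H]3Oc4cc(OCc5ccccc5)cc(OCc5ccccc5)c4C[C@@H]3O)cc(OCc3ccccc3)c(OCc3ccccc3)c2c(=O)c1OCc1ccccc1 | intermediate
17 | 3,4,6-tris(benzyloxy)-1,7-bis[(2R)-5,7-bis(benzyloxy)-3-oxochroman-2-yl]-5H-benzo[7]annulen-5-one | O=C1Cc2c(OCc3ccccc3)cc(OCc3ccccc3)cc2O[C@@H]1c1ccc2c([C@H]3Oc4cc(OCc5ccccc5)cc(OCc5ccccc5)c4CC3=O)cc(OCc3ccccc3)c(OCc3ccccc3)c2c(=O)c1OCc1ccccc1 | intermediate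
18 | 3,4,6-tris(benzyloxy)-1,7-bis[(2R,3R)-5,7-bis(benzyloxy)-3-hydroxychroman-2-yl]-5H-benzo[7]annulen-5-one | O[C@@H]1Cc2c(OCc3ccccc3)cc(OCc3ccccc3)cc2O[C@@H]1c1ccc2c([C@H]3Oc4cc(OCc5ccccc5)cc(OCc5ccccc5)c4C[C@H]3O)cc(OCc3ccccc3)c(OCc3ccccc3)c2c(=O)c1OCc1ccccc1 | intermediate
19 | 3,4,5-tris(benzyloxy)benzoic acid | O=C(O)c1cc(OCc2ccccc2)c(OCc2ccccc2)c(OCc2ccccc2)c1 | starting material
20 | 3,4,6-tris(benzyloxy)-1,7-bis[(2R,3R)-5,7-bis(benzyloxy)-3-(3,4,5-tris(benzyloxy)benzoyloxy)chroman-2-yl]-5H-benzo[7]annulen-5-one | O=C(O[C@@H]1Cc2c(OCc3ccccc3)cc(OCc3ccccc3)cc2O[C@@H]1c1ccc2c([C@H]3Oc4cc(OCc5ccccc5)cc(OCc5ccccc5)c4C[C@H]3OC(=O)c3cc(OCc4ccccc4)c(OCc4ccccc4)c(OCc4ccccc4)c3)cc(OCc3ccccc3)c(OCc3ccccc3)c2c(=O)c1OCc1ccccc1)c1cc(OCc2ccccc2)c(OCc2ccccc2)c(OCc2ccccc2)c1 | intermediate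
21 | 3,4,6-trihydroxy-1,7-bis[(2R,3R)-5,7-dihydroxy-3-(3,4,5-trihydroxybenzoyloxy)chroman-2-yl]-5H-benzo[7]annulen-5-one (CNP0283148.1) | O=C(O[C@@H]1Cc2c(O)cc(O)cc2O[C@@H]1c1ccc2c([C@H]3Oc4cc(O)cc(O)c4C[C@H]3OC(=O)c3cc(O)c(O)c(O)c3)cc(O)c(O)c2c(=O)c1O)c1cc(O)c(O)c(O)c1 | target

**Step count**

Total steps: 13. Longest linear sequence: 13 steps (1 and 2 to 21).

**Steps most likely to fail**

Step 8. The risk is that gold-induced ionisation of the benzylic, propargylic C2–O bonds competes with ring closure, which would erode the C2 configuration or fragment the ethers; the reaction could also stall after one ring has closed. The fallback forms C3=C4 by olefin metathesis instead; it sets out from 11 and 12 and comes back at 14. Diol 11 would be semihydrogenated (H2, Pd/CaCO3 poisoned with Pb(OAc)2, quinoline, EtOAc) to 3,4,6-tris(benzyloxy)-1,7-bis[(1R)-1-hydroxyprop-2-en-1-yl]-5H-benzo[7]annulen-5-one F1. Phenol 12 would be ortho-formylated (MgCl2, Et3N, paraformaldehyde, MeCN, reflux) to 4,6-bis(benzyloxy)-2-hydroxybenzaldehyde F2 and methylenated (Ph3PCH3Br, KOt-Bu, THF) to 3,5-bis(benzyloxy)-2-vinylphenol F3. Mitsunobu coupling of F1 with F3 (PPh3, DIAD, toluene, 0 °C) should give, with inversion, 3,4,6-tris(benzyloxy)-1,7-bis[(1S)-1-(3,5-bis(benzyloxy)-2-vinylphenoxy)prop-2-en-1-yl]-5H-benzo[7]annulen-5-one F4. Twofold ring-closing metathesis with the second-generation Grubbs catalyst (CH2Cl2, 40 °C) should then expel ethylene and give 14 without any cationic intermediate.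

Step 1. The risk is that the free formyl groups are consumed (hydration, over-oxidation, condensation with the electron-rich phenols), that addition to the formyl-activated quinone is misdirected, or that self-condensation of the pyrogallol partner outruns the cross-reaction. The fallback runs the condensation at the ester level and adjusts the oxidation state afterwards. It does not set out from a numbered compound: it replaces 1 and 2 by their purchased methyl esters, methyl 3,4-dihydroxybenzoate F5 and methyl 2,3,4-trihydroxybenzoate F6, and comes back at 6. The same iodate condensation (NaIO3, H2O/acetone) should give dimethyl 3,4,6-trihydroxy-5-oxo-5H-benzo[7]annulene-1,7-dicarboxylate F7. Benzylation (BnBr, K2CO3, DMF) should give dimethyl 3,4,6-tris(benzyloxy)-5-oxo-5H-benzo[7]annulene-1,7-dicarboxylate F8. Reduction (i-Bu2AlH, CH2Cl2, −78 °C) should give 3,4,6-tris(benzyloxy)-1,7-bis(hydroxymethyl)-5H-benzo[7]annulen-5-one F9, and MnO2 (CH2Cl2, rt) should return dialdehyde 6.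

Step 5. The risk is poor or reversed facial discrimination, because both ketone substituents (aryl and alkynyl) are π-groups that can compete for the position next to the catalyst arene. The fallback bypasses the ketone; it sets out from 6 and 7 and comes back at 10. Catalytic enantioselective alkynylation of both aldehydes of 6 with 7 (Me2Zn, ProPhenol ligand, Ph3PO, toluene, 0 °C) should give 10 directly. Face selection then rests on hydrogen against aryl at the aldehyde, and the ligand antipode would be chosen to give the S carbinols. No compound outside the list is formed (F0).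

**Further compounds**

F1 | step 8 | 3,4,6-tris(benzyloxy)-1,7-bis[(1R)-1-hydroxyprop-2-en-1-yl]-5H-benzo[7]annulen-5-one | C=C[C@@H](O)c1ccc2c([C@@H](C=C)O)cc(OCc3ccccc3)c(OCc3ccccc3)c2c(=O)c1OCc1ccccc1
F2 | step 8 | 4,6-bis(benzyloxy)-2-hydroxybenzaldehyde | O=Cc1c(O)cc(OCc2ccccc2)cc1OCc1ccccc1
F3 | step 8 | 3,5-bis(benzyloxy)-2-vinylphenol | C=Cc1c(O)cc(OCc2ccccc2)cc1OCc1ccccc1
F4 | step 8 | 3,4,6-tris(benzyloxy)-1,7-bis[(1S)-1-(3,5-bis(benzyloxy)-2-vinylphenoxy)prop-2-en-1-yl]-5H-benzo[7]annulen-5-one | C=C[C@H](Oc1cc(OCc2ccccc2)cc(OCc2ccccc2)c1C=C)c1ccc2c([C@H](C=C)Oc3cc(OCc4ccccc4)cc(OCc4ccccc4)c3C=C)cc(OCc3ccccc3)c(OCc3ccccc3)c2c(=O)c1OCc1ccccc1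
F5 | step 1 | methyl 3,4-dihydroxybenzoate (purchased) | COC(=O)c1ccc(O)c(O)c1
F6 | step 1 | methyl 2,3,4-trihydroxybenzoate (purchased) | COC(=O)c1ccc(O)c(O)c1O
F7 | step 1 | dimethyl 3,4,6-trihydroxy-5-oxo-5H-benzo[7]annulene-1,7-dicarboxylate | COC(=O)c1ccc2c(C(=O)OC)cc(O)c(O)c2c(=O)c1O
F8 | step 1 | dimethyl 3,4,6-tris(benzyloxy)-5-oxo-5H-benzo[7]annulene-1,7-dicarboxylate | COC(=O)c1ccc2c(C(=O)OC)cc(OCc3ccccc3)c(OCc3ccccc3)c2c(=O)c1OCc1ccccc1
F9 | step 1 | 3,4,6-tris(benzyloxy)-1,7-bis(hydroxymethyl)-5H-benzo[7]annulen-5-one | OCc1ccc2c(CO)cc(OCc3ccccc3)c(OCc3ccccc3)c2c(=O)c1OCc1ccccc1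
F0 | step 5 | none | none
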